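**Plan**

1. Retrosynthesis: cut (a) the two aryl O–benzyl bonds; (b) C3–O and C4–H, i.e. undo a syn-hydration of a C3=C4 bond, back to the meso cis-2,5-diaryl-3,4-dimethyl-2,5-dihydrofuran; (c) C2–C3 and C4–C5 together, a (3+2) cycloreversion to a carbonyl ylide and but-2-yne; (d) the ylide back to a stilbene oxide, the oxirane to the stilbene, and its C=C to two molecules of O-benzylvanillin.
2. Enabling feature: ring atoms C2–O1–C5 form a bis-benzylic ether flanked by two identical guaiacyl rings. This is a latent symmetrical four-electron C–O–C dipole, released from the oxirane by cleavage of its C–C bond. C3/C4 carry cis-methyls with OH and H on one face, the signature of syn addition to a but-2-yne-derived alkene.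
3. An alkyne, not a butenyl partner, is used because the all-cis aryl/methyl/methyl/aryl array is the contra-steric outcome of an alkene cycloaddition. It is the natural outcome of adding B–H to the dihydrofuran from the face away from both aryl groups. The symmetrical alkyne also makes the cycloadduct meso.
4. Forward: reductive coupling gives the stilbene and epoxidation the oxirane; the cycloaddition builds the only new ring (the oxolane, as its 2,5-dihydro form) in one event; hydroboration–oxidation and hydrogenolysis finish.
5. Stereochemistry: C2/C5 cis from the W-shaped ylide; C3/C4 relative to them from syn B–H addition anti to the aryls and retentive oxidation; absolute configuration from enantiotopic-group-selective hydroboration of the meso alkene with IpcBH2 from (−)-α-pinene.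

Key step: step 3

Remark on the chemistry (assumption): the sense in which IpcBH2 selects between the two enantiotopic alkene carbons is extrapolated from trisubstituted cycloalkenes. The reagent from (−)-α-pinene is written; if the other carbon is borylated, the reagent from (+)-α-pinene is used instead. The oxirane is racemic, which is immaterial because its stereocentres are erased in the planar ylide.

**Route**

Step 1
Reactants: 1 4-(benzyloxy)-3-methoxybenzaldehyde (two molecules)
Product: 2 (E)-1,2-bis[4-(benzyloxy)-3-methoxyphenyl]ethene
Conditions: TiCl4, Zn, THF, 0 °C then reflux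
Reagents that add atoms: none
Why: McMurry coupling, in which low-valent titanium reductively couples and deoxygenates two aryl aldehyde carbonyls and should give the less crowded E-stilbene; no stereocentre is formed.

Step 2
Reactants: 2 (E)-1,2-bis[4-(benzyloxy)-3-methoxyphenyl]ethene
Product: 3 trans-2,3-bis[4-(benzyloxy)-3-methoxyphenyl]oxirane (racemic)
Conditions: dimethyldioxirane (ca. 0.07 M in acetone, freshly prepared from acetone and KHSO5), CH2Cl2, 0 °C; evaporate and use crude, no silica
Reagents that add atoms: dimethyldioxirane, CC1(C)OO1
Why: Dioxirane epoxidation is a concerted, stereospecific oxygen transfer under neutral conditions, so the trans-oxirane should form without acid that would open this electron-rich epoxide; acetone is the only by-product.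

Step 3
Reactants: 3 trans-2,3-bis[4-(benzyloxy)-3-methoxyphenyl]oxirane; 4 but-2-yne
Product: 6 (2R,5S)-2,5-bis[4-(benzyloxy)-3-methoxyphenyl]-3,4-dimethyl-2,5-dihydrofuran (cis, meso), via carbonyl ylide 5 (not isolated)
Conditions: 9,10-dicyanoanthracene (5 mol %), but-2-yne/MeCN ca. 1:1 (alkyne in large excess), 420 nm LEDs, sealed tube, Ar, 10 °C
Reagents that add atoms: none
Why: Proposed new method: the excited dicyanoanthracene oxidises a guaiacyl ring of 3, the oxirane C–C bond of the radical cation breaks, and back electron transfer gives the planar W-shaped ylide 5, a four-electron C–O–C dipole with a small frontier-orbital gap that should add suprafacially across the alkyne in a concerted, strongly exothermic (3+2) cycloaddition; uncaptured 5 only recloses to the oxirane, which re-enters the cycle whatever its geometry, so a slow dipolarophile used as co-solvent can still drain it, and but-2-yne is too hard to oxidise to be attacked by the sensitiser. The closest known reaction types are the same electron-transfer-sensitised carbonyl ylide cycloaddition of 2,3-diaryloxiranes with electron-poor alkynes and alkenes, and the addition of non-stabilised carbonyl ylides to unactivated alkynes. The oxolane ring closes in this single intermolecular (3+2) event, which forms C2–C3 and C4–C5 together while the ring oxygen and both C–O bonds are already in place. The two new stereocentres C2 and C5 are set cis by the exo,exo geometry of 5, in which both aryl groups point away from the C–O–C angle and are carried to the same face of the new ring. Because the alkyne is symmetrical there is no regio-, endo/exo or facial question and 6 is meso; the selectivity the step needs is capture of 5 before it decays and no oxidative aromatisation of 6 to the furan, which the large excess of alkyne, exclusion of oxygen and moderate conversion should secure.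

Step 4
Reactants: 6 (2R,5S)-2,5-bis[4-(benzyloxy)-3-methoxyphenyl]-3,4-dimethyl-2,5-dihydrofuran
Product: 8 (2R,3S,4R,5R)-2,5-bis[4-(benzyloxy)-3-methoxyphenyl]-3,4-dimethyloxolan-3-ol, via dialkylborane 7 (not isolated)
Conditions: IpcBH2 [monoisopinocampheylborane from (−)-α-pinene, THF solution freshly liberated from its TMEDA adduct with BF3·OEt2 and filtered], THF, −25 to 0 °C; then NaOH, H2O2, 0 °C to rt
Reagents that add atoms: hydrogen peroxide, OO (oxygen of the new hydroxyl; boron and the isopinocampheyl group of the borane, C[C@@H]1[C@@H](B)C[C@H]2C[C@@H]1C2(C)C, appear only in 7)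
Why: Proposed new method: four-centre syn addition of a B–H bond of IpcBH2 across the tetrasubstituted C3=C4 bond from the face opposite the two cis aryl groups should place boron and hydrogen anti to the aryls and both methyls syn to them, the chiral isopinocampheyl group deciding which of the two enantiotopic alkene carbons takes boron (C3, sense extrapolated from 1-methylcycloalkenes), and alkaline peroxide then replaces boron by hydroxyl with retention; the closest known reaction types are the asymmetric hydroboration of trisubstituted cycloalkenes with IpcBH2 and the hydroboration–oxidation of tetrasubstituted alkenes with BH3, which the small monoalkylborane and the open alkene face should allow to be combined.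

Step 5
Reactants: 8 (2R,3S,4R,5R)-2,5-bis[4-(benzyloxy)-3-methoxyphenyl]-3,4-dimethyloxolan-3-ol
Product: 9 (2R,3S,4R,5R)-2,5-bis(4-hydroxy-3-methoxyphenyl)-3,4-dimethyloxolan-3-ol
Conditions: H2 (1 atm), Pd/C, EtOAc/MeOH, rt, short reaction time
Reagents that add atoms: none
Why: Catalytic hydrogenolysis cleaves aryl benzyl ethers faster than the ring benzylic C–O bonds, so brief exposure should free both phenols without touching the four stereocentres.

**Compound list**

1 | 4-(benzyloxy)-3-methoxybenzaldehyde (O-benzylvanillin) | COc1cc(C=O)ccc1OCc1ccccc1 | starting material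
2 | (E)-1,2-bis[4-(benzyloxy)-3-methoxyphenyl]ethene | COc1cc(/C=C/c2ccc(OCc3ccccc3)c(OC)c2)ccc1OCc1ccccc1 | intermediate
3 | trans-2,3-bis[4-(benzyloxy)-3-methoxyphenyl]oxirane (racemic; the 2S,3S enantiomer is drawn) | COc1cc([C@@H]2O[C@H]2c3ccc(OCc4ccccc4)c(OC)c3)ccc1OCc1ccccc1 | intermediate
4 | but-2-yne | CC#CC | starting material
5 | W-shaped carbonyl ylide, bis[4-(benzyloxy)-3-methoxybenzylidene]oxonium ylide with both aryl groups exo (not isolated) | COc1cc(/C=[O+]/[CH-]c2ccc(OCc3ccccc3)c(OC)c2)ccc1OCc1ccccc1 | intermediate
6 | (2R,5S)-2,5-bis[4-(benzyloxy)-3-methoxyphenyl]-3,4-dimethyl-2,5-dihydrofuran (cis, meso) | COc1cc([C@H]2O[C@@H](c3ccc(OCc4ccccc4)c(OC)c3)C(C)=C2C)ccc1OCc1ccccc1 | intermediate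
7 | [2,5-bis(4-benzyloxy-3-methoxyphenyl)-3,4-dimethyloxolan-3-yl](isopinocampheyl)borane, boron on C3 anti to the aryl groups, spatial arrangement as in 8 (not isolated) | COc1cc([C@H]2O[C@@H](c3ccc(OCc4ccccc4)c(OC)c3)[C@@H](C)[C@]2(C)B[C@H]5C[C@H]6C[C@@H]([C@@H]5C)C6(C)C)ccc1OCc1ccccc1 | intermediate
8 | (2R,3S,4R,5R)-2,5-bis[4-(benzyloxy)-3-methoxyphenyl]-3,4-dimethyloxolan-3-ol | COc1cc([C@H]2O[C@@H](c3ccc(OCc4ccccc4)c(OC)c3)[C@@H](C)[C@]2(C)O)ccc1OCc1ccccc1 | intermediate
9 | (2R,3S,4R,5R)-2,5-bis(4-hydroxy-3-methoxyphenyl)-3,4-dimethyloxolan-3-ol | COc1cc([C@H]2O[C@@H](c3ccc(O)c(OC)c3)[C@@H](C)[C@]2(C)O)ccc1O | target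

**Step count and risks**

Total step count: 5. Longest linear sequence: 5 steps (1 → 2 → 3 → 6 → 8 → 9; but-2-yne enters at step 3).

Steps most likely to fail:

Step 3 (proposed new method). The unactivated alkyne may capture the short-lived ylide too slowly, so that return to the oxirane, fragmentation of the ylide and oxidative aromatisation of the product take over. The fallback sets out from 3 and uses the same sensitised cycloaddition with dimethyl acetylenedicarboxylate, an electron-poor alkyne of the known dipolarophile class. This should give dimethyl (2R,5S)-2,5-bis[4-(benzyloxy)-3-methoxyphenyl]-2,5-dihydrofuran-3,4-dicarboxylate F1. Reduction with i-Bu2AlH (CH2Cl2, −78 °C) should give the bis(hydroxymethyl) compound, the 3,4-diyldimethanol F2. Treatment with MsCl/Et3N in THF at −20 °C forms the bis(methanesulfonate) F3, which is reduced in the same flask with LiBHEt3 to the two methyl groups. The sequence comes back to the route at 6.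

Step 4 (proposed new method). Addition to the tetrasubstituted alkene may be slow, with loss of α-pinene from the reagent and unselective background hydroboration, or the reagent may discriminate poorly between the two enantiotopic alkene carbons. The fallback sets out from 6 and gives up reagent control: BH3·THF (0 °C to rt) followed by NaOH/H2O2 is known to hydroborate tetrasubstituted alkenes and should add from the same face anti to the aryl groups. This gives the racemate, i.e. 8 together with its mirror image (2S,3R,4S,5S)-2,5-bis[4-(benzyloxy)-3-methoxyphenyl]-3,4-dimethyloxolan-3-ol F4. Preparative chromatography on a chiral stationary phase separates the two, and the sequence comes back to the route at 8.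

Step 2. The electron-rich oxirane may open or rearrange (acid-induced ring opening, Meinwald rearrangement) during its formation or isolation. The fallback sets out from 1 and avoids any oxidant or acid. NaBH4 (MeOH, 0 °C) should give [4-(benzyloxy)-3-methoxyphenyl]methanol F5. PBr3 (CH2Cl2, 0 °C) should give 1-(benzyloxy)-4-(bromomethyl)-2-methoxybenzene F6. Tetrahydrothiophene (acetone, rt) should give 1-[4-(benzyloxy)-3-methoxybenzyl]thiolan-1-ium bromide F7. The sulfonium ylide from F7 (aqueous NaOH/CH2Cl2, rt) reacts with a second molecule of 1 in a sulfonium ylide epoxidation that is known to give trans-stilbene oxides under basic conditions. The sequence comes back to the route at 3, which is then used crude in step 3.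

**Further compounds**

F1 | step 3 | dimethyl (2R,5S)-2,5-bis[4-(benzyloxy)-3-methoxyphenyl]-2,5-dihydrofuran-3,4-dicarboxylate (cis, meso) | COc1cc([C@H]2O[C@@H](c3ccc(OCc4ccccc4)c(OC)c3)C(C(=O)OC)=C2C(=O)OC)ccc1OCc1ccccc1
F2 | step 3 | [(2R,5S)-2,5-bis[4-(benzyloxy)-3-methoxyphenyl]-2,5-dihydrofuran-3,4-diyl]dimethanol | COc1cc([C@H]2O[C@@H](c3ccc(OCc4ccccc4)c(OC)c3)C(CO)=C2CO)ccc1OCc1ccccc1
F3 | step 3 | [(2R,5S)-2,5-bis[4-(benzyloxy)-3-methoxyphenyl]-2,5-dihydrofuran-3,4-diyl]bis(methylene) dimethanesulfonate | COc1cc([C@H]2O[C@@H](c3ccc(OCc4ccccc4)c(OC)c3)C(COS(C)(=O)=O)=C2COS(C)(=O)=O)ccc1OCc1ccccc1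
F4 | step 4 | (2S,3R,4S,5S)-2,5-bis[4-(benzyloxy)-3-methoxyphenyl]-3,4-dimethyloxolan-3-ol (enantiomer of 8) | COc1cc([C@@H]2O[C@H](c3ccc(OCc4ccccc4)c(OC)c3)[C@H](C)[C@@]2(C)O)ccc1OCc1ccccc1
F5 | step 2 | [4-(benzyloxy)-3-methoxyphenyl]methanol | COc1cc(CO)ccc1OCc1ccccc1
F6 | step 2 | 1-(benzyloxy)-4-(bromomethyl)-2-methoxybenzene | COc1cc(CBr)ccc1OCc1ccccc1
F7 | step 2 | 1-[4-(benzyloxy)-3-methoxybenzyl]thiolan-1-ium bromide | COc1cc(C[S+]2CCCC2)ccc1OCc1ccccc1.[Br-]
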